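**Retrosynthetic overview**
- Target ⇒ an ortho-aroyl aryl oxazoline. One acid-catalysed isomerisation opens the oxazoline (a latent N-(2-hydroxyethyl)amide) and closes first the furan ring, then the lactam ring; a chiral Brønsted acid catalyst (named in step 6) sets the spiro centre.
- Keto oxazoline ⇒ aryl–carbonyl bond: ortho-lithiated 2-(3-methoxyphenyl)oxazoline + a peri-fused naphtholactone. The lactone carbonyl becomes the spiro carbon and its ring oxygen the furan oxygen; the lithiation fixes the spiro carbon ortho to OMe.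
- Naphtholactone ⇒ 7-methoxyphthalide + a 2-methylmalonaldehyde equivalent (aldol, then Friedel–Crafts cyclodehydration across C3/C4 of the phthalide builds the methyl-bearing benzene ring); phthalide ⇒ 3-methoxybenzyl alcohol + CO2.
- Ring order: oxazoline (temporary) and phthalide lactone → second naphthalene ring → furan ring and lactam ring together in the last step.

The catalyst enantiomer in step 6 is the one that gives the (S)-spiro centre; the sense of induction must be established on the first run.

**Step 1**
Reactants: 1 3-methoxybenzonitrile + 2 2-aminoethanol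
Product: 3 2-(3-methoxyphenyl)-4,5-dihydro-1,3-oxazole
Conditions: ZnCl2 (5 mol %), PhCl, reflux
Reagents that add atoms: none
Why: Witte–Seeliger oxazoline synthesis, in which the zinc-activated nitrile is attacked by the amine and the amidine cyclises through the hydroxyl with loss of NH3; no stereocentre.

**Step 2**
Reactants: 4 3-methoxybenzyl alcohol
Product: 7 7-methoxyphthalide, via dilithio alkoxide 5 (not isolated), via hydroxy acid 6 (not isolated)
Conditions: n-BuLi (2.2 equiv), TMEDA, hexane, 0 °C → rt; CO2, −78 °C → rt; 2 M HCl, rt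
Reagents that add atoms: carbon dioxide O=C=O
Why: Directed ortho-metalation, in which the lithium alkoxide and the methoxy group together direct lithiation to the carbon between them, CO2 traps the aryllithium and the hydroxy acid lactonises on acidification; no stereocentre.

**Step 3**
Reactants: 7 7-methoxyphthalide + 8 (E)-3-ethoxy-2-methylprop-2-enal
Product: 11 3-methoxy-7-methyl-2H-naphtho[1,8-bc]furan-2-one, via phthalide lithium enolate 9 (not isolated), via enal 10 (not isolated)
Conditions: LiN(iPr)2 (1.1 equiv), THF, −78 °C; 8, −78 → 0 °C; 2 M HCl, rt; then MsOH (3 equiv), CH2Cl2, 0 °C → rt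
Reagents that add atoms: none
Why: Aldol addition of the phthalide enolate to the β-ethoxyacrolein and acid transposition give enal 10 (loss of EtOH), and MsOH closes the new ring by Bradsher-type Friedel–Crafts cyclodehydration at the only reachable position, para to OMe, with aromatisation by loss of water; the stereocentre and alkene geometry of 10 are erased.

**Step 4**
Reactants: 11 3-methoxy-7-methyl-2H-naphtho[1,8-bc]furan-2-one
Product: 12 3-hydroxy-7-methyl-2H-naphtho[1,8-bc]furan-2-one
Conditions: BCl3 (2 equiv), CH2Cl2, −78 → 0 °C; H2O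
Reagents that add atoms: none
Why: Chelation-assisted Lewis acid ether cleavage, in which BCl3 bound to the lactone carbonyl removes the adjacent methyl ether (the only one present) while the aryl lactone survives at low temperature.

**Step 5**
Reactants: 3 2-(3-methoxyphenyl)-4,5-dihydro-1,3-oxazole + 12 3-hydroxy-7-methyl-2H-naphtho[1,8-bc]furan-2-one
Product: 15 2-[2-(2,8-dihydroxy-6-methyl-1-naphthoyl)-3-methoxyphenyl]-4,5-dihydro-1,3-oxazole, via aryllithium 13 (not isolated), via lithium naphtholate 14 (not isolated)
Conditions: 3: s-BuLi (1.1 equiv), TMEDA, THF, −78 °C; 12: LiN(SiMe3)2 (1.0 equiv), THF, −78 °C; combine, −78 → −20 °C; sat. aq. NH4Cl, 0 °C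
Reagents that add atoms: none
Why: Directed ortho-metalation between oxazoline and OMe (Meyers aryloxazoline lithiation) followed by nucleophilic acyl substitution on the strained aryl lactone, whose tetrahedral intermediate collapses to the peri-naphtholate so the doubly flanked ketone is not attacked again; the phenol is masked as its lithium salt, no stereocentre is formed, and any 16 formed on work-up is carried along since it is the next intermediate.

**Step 6**
Reactants: 15 2-[2-(2,8-dihydroxy-6-methyl-1-naphthoyl)-3-methoxyphenyl]-4,5-dihydro-1,3-oxazole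
Product: 18 (S)-3'-hydroxy-2-(2-hydroxyethyl)-7-methoxy-7'-methylspiro[isoindoline-1,2'-naphtho[1,8-bc]furan]-3-one, via spiro iminolactone 16 (not isolated), via quinone methide amide 17 (not isolated)
Conditions: 3,3'-bis(2,4,6-triisopropylphenyl)-1,1'-binaphthyl-2,2'-diyl hydrogen phosphate (10 mol %, the enantiomer that leads to the (S)-spiro centre), PhMe, 40 °C
Reagents that add atoms: none
Why: Proposed new method: the acid protonates the oxazoline, the peri-hemiketal oxygen of the ketone adds to it and the oxazoline opens to spiro iminolactone 16 (furan ring; as in Meyers hydroxyl-to-oxazoline transfers), N-protonated 16 ionises to ortho-quinone methide amide 17, whose aryl axis rotates freely, and the phosphate, hydrogen-bonded to the quinone methide carbonyl and the amide N–H, delivers nitrogen to one face to close the lactam and set the (S)-centre; the closest known reaction types are the imidate-to-amide (Chapman/Mumm) isomerisation, rhodamine spirolactam closure and chiral phosphoric acid-catalysed aza-additions to ortho-quinone methides, and the non-basic lactam does not re-ionise under the weak acid, so the centre is kept.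

**Compound list**
1 | 3-methoxybenzonitrile | COc1cccc(C#N)c1 | starting material
2 | 2-aminoethanol | NCCO | starting material
3 | 2-(3-methoxyphenyl)-4,5-dihydro-1,3-oxazole | COc1cccc(C2=NCCO2)c1 | intermediate
4 | 3-methoxybenzyl alcohol | COc1cccc(CO)c1 | starting material
5 | lithium (2-lithio-3-methoxyphenyl)methanolate (dilithio alkoxide) | COc1cccc(CO[Li])c1[Li] | intermediate
6 | 2-(hydroxymethyl)-6-methoxybenzoic acid | COc1cccc(CO)c1C(=O)O | intermediate
7 | 7-methoxyphthalide (7-methoxy-2-benzofuran-1(3H)-one) | COc1cccc2COC(=O)c12 | intermediate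
8 | (E)-3-ethoxy-2-methylprop-2-enal | CCO/C=C(\C)C=O | starting material
9 | lithium enolate of 7 (drawn as 3-lithio-7-methoxyphthalide) | COc1cccc2C([Li])OC(=O)c12 | intermediate
10 | 3-(4-methoxy-3-oxo-1,3-dihydro-2-benzofuran-1-yl)-2-methylprop-2-enal (racemic, E/Z mixture) | COc1cccc2C(C=C(C)C=O)OC(=O)c12 | intermediate
11 | 3-methoxy-7-methyl-2H-naphtho[1,8-bc]furan-2-one | COc1ccc2cc(C)cc3OC(=O)c1c23 | intermediate
12 | 3-hydroxy-7-methyl-2H-naphtho[1,8-bc]furan-2-one | Oc1ccc2cc(C)cc3OC(=O)c1c23 | intermediate
13 | 2-(2-lithio-3-methoxyphenyl)-4,5-dihydro-1,3-oxazole | COc1cccc(C2=NCCO2)c1[Li] | intermediate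
14 | lithium 7-methyl-2-oxo-2H-naphtho[1,8-bc]furan-3-olate | [Li]Oc1ccc2cc(C)cc3OC(=O)c1c23 | intermediate
15 | 2-[2-(2,8-dihydroxy-6-methyl-1-naphthoyl)-3-methoxyphenyl]-4,5-dihydro-1,3-oxazole (achiral; in equilibrium with its peri-hemiketal) | COc1cccc(C2=NCCO2)c1C(=O)c1c(O)ccc2cc(C)cc(O)c12 | intermediate
16 | 3'-hydroxy-3-[(2-hydroxyethyl)imino]-7-methoxy-7'-methyl-3H-spiro[2-benzofuran-1,2'-naphtho[1,8-bc]furan] (racemic spiro iminolactone) | COc1cccc2c1C1(Oc3cc(C)cc4ccc(O)c1c34)OC2=NCCO | intermediate
17 | N-(2-hydroxyethyl)-3-methoxy-2-(7-methyl-3-oxo-3H-naphtho[1,8-bc]furan-2-yl)benzamide (ortho-quinone methide amide, achiral) | COc1cccc(C(=O)NCCO)c1C1=C2C(=O)C=Cc3cc(C)cc(O1)c23 | intermediate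
18 | (S)-3'-hydroxy-2-(2-hydroxyethyl)-7-methoxy-7'-methylspiro[isoindoline-1,2'-naphtho[1,8-bc]furan]-3-one | COc1cccc2c1[C@]1(Oc3cc(C)cc4ccc(O)c1c34)N(CCO)C2=O | target

**Step count and risks**
Total steps: 6. Longest linear sequence: 5 (steps 2, 3, 4, 5, 6; step 1 is the convergent branch).

Most likely to fail:

- Step 6 (untested isomerisation; enantioselectivity is not secured). Fallback, setting out from 15 and returning at 18: 15 is isomerised with an achiral acid (diphenyl hydrogen phosphate, 10 mol %, PhMe, 60 °C) to racemic 3'-hydroxy-2-(2-hydroxyethyl)-7-methoxy-7'-methylspiro[isoindoline-1,2'-naphtho[1,8-bc]furan]-3-one F1. F1 is resolved by preparative supercritical-fluid chromatography on an amylose tris(3,5-dimethylphenylcarbamate) phase. The (S)-enantiomer is 18; the (R)-enantiomer F2 is re-equilibrated to F1 with CF3CO2H in CH2Cl2 and resolved again.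

- Step 3 (the aldol adduct must transpose cleanly, and the enal must reach the Z geometry before the Friedel–Crafts closure). Fallback, setting out from 7 and returning at 11: benzylic bromination (N-bromosuccinimide, cat. azobisisobutyronitrile, PhCF3, reflux) gives 3-bromo-7-methoxyphthalide F3. PPh3 (MeCN, reflux) gives (4-methoxy-3-oxo-1,3-dihydro-2-benzofuran-1-yl)triphenylphosphonium bromide F4. Wittig reaction with methacrolein (Et3N, CH2Cl2, rt) gives 7-methoxy-3-(2-methylprop-2-en-1-ylidene)-2-benzofuran-1(3H)-one F5. Irradiation (medium-pressure Hg lamp, Pyrex, cat. I2, air, PhMe) isomerises the alkene, closes the ring by 6π-electrocyclisation onto C4 and dehydrogenates (Mallory-type oxidative photocyclisation) to 11.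

- Step 5 (the lithium naphtholate of the lactone may be too insoluble or too electron-rich to be acylated). Fallback, setting out from 12 and returning at 15: 12 is silylated (t-BuMe2SiCl, imidazole, DMF, rt) to 3-(tert-butyldimethylsilyloxy)-7-methyl-2H-naphtho[1,8-bc]furan-2-one F6. This neutral, more electrophilic lactone is opened by 13 (made from 3 as in step 5; THF, −78 °C) to 2-[2-(2-(tert-butyldimethylsilyloxy)-8-hydroxy-6-methyl-1-naphthoyl)-3-methoxyphenyl]-4,5-dihydro-1,3-oxazole F7. Bu4NF buffered with AcOH (THF, 0 °C) removes the silyl group to give 15.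

**Further compounds**
F1 | step 6 | racemic 3'-hydroxy-2-(2-hydroxyethyl)-7-methoxy-7'-methylspiro[isoindoline-1,2'-naphtho[1,8-bc]furan]-3-one | COc1cccc2c1C1(Oc3cc(C)cc4ccc(O)c1c34)N(CCO)C2=O
F2 | step 6 | (R)-3'-hydroxy-2-(2-hydroxyethyl)-7-methoxy-7'-methylspiro[isoindoline-1,2'-naphtho[1,8-bc]furan]-3-one | COc1cccc2c1[C@@]1(Oc3cc(C)cc4ccc(O)c1c34)N(CCO)C2=O
F3 | step 3 | 3-bromo-7-methoxyphthalide (racemic) | COc1cccc2C(Br)OC(=O)c12
F4 | step 3 | (4-methoxy-3-oxo-1,3-dihydro-2-benzofuran-1-yl)triphenylphosphonium bromide (racemic) | COc1cccc2C(OC(=O)c12)[P+](c1ccccc1)(c1ccccc1)c1ccccc1.[Br-]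
F5 | step 3 | 7-methoxy-3-(2-methylprop-2-en-1-ylidene)-2-benzofuran-1(3H)-one (E/Z mixture) | COc1cccc2C(=CC(C)=C)OC(=O)c12
F6 | step 5 | 3-(tert-butyldimethylsilyloxy)-7-methyl-2H-naphtho[1,8-bc]furan-2-one | CC(C)(C)[Si](C)(C)Oc1ccc2cc(C)cc3OC(=O)c1c23
F7 | step 5 | 2-[2-(2-(tert-butyldimethylsilyloxy)-8-hydroxy-6-methyl-1-naphthoyl)-3-methoxyphenyl]-4,5-dihydro-1,3-oxazole | COc1cccc(C2=NCCO2)c1C(=O)c1c(O[Si](C)(C)C(C)(C)C)ccc2cc(C)cc(O)c12
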